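At 20 min you read four flasks at −20 °C, and the reading is a share of the free monomer charged, so the zero of the scale is a flask with 100 percent in chains: a point below that is monomer still free or monomer lost from the chains.

| flask | free monomer | initiator | temperature | remark | time |
|---|---|---|---|---|---|
| green | 0.80 M | 0.29 mol% (in portions, 3) | −25 °C | run made earlier; portions every 2.0 min |  |
| amber | 0.80 M | 0.81 mol% (in portions, 3) | −14 °C | run made earlier; portions every 2.0 min |  |
| blue | 0.48 M | 0.2 mol% (in portions, 3) | −25 °C | run made earlier; portions every 2.0 min |  |
| gamma | 0.80 M | 0.6 mol% (in portions, 3) | −20 °C | the portions of initiator follow each other after 2.0 min, the first at the start | 20 min |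
| zeta | 0.25 M | 0.6 mol% (in portions, 3) | −20 °C | the portions of initiator follow each other after 2.0 min, the first at the start | 20 min |
| theta | 0.80 M | 0.2 mol% (in portions, 3) | −20 °C | the portions of initiator follow each other after 2.0 min, the first at the start | 20 min |
| epsilon | 0.25 M | 0.2 mol% (in portions, 3) | −20 °C | the portions of initiator follow each other after 2.0 min, the first at the start | 20 min |

| green: time / min | green: monomer in chains / % | amber: time / min | amber: monomer in chains / % | blue: time / min | blue: monomer in chains / % |
|---|---|---|---|---|---|
| 2.00 | 18.4 | 0.833 | 40.5 | 0.833 | 2.3 |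
| 4.00 | 45.9 | 1.50 | 62.2 | 2.50 | 9.9 |
| 6.00 | 67.2 | 3.00 | 79.7 | 5.00 | 29.5 |
| 8.00 | 79.4 | 5.00 | 65.9 | 8.00 | 51.9 |
| 10.0 | 88.5 | 10.0 | 65.2 | 10.0 | 60.2 |

(scatter of a reading: 1 percentage point)

1. the flasks by amount of monomer in chains, in percent of the free monomer charged, highest first, at 20 min (gamma / zeta / theta / epsilon)
2. the amount of monomer in chains, in percent of the free monomer charged of the flask you put first, at 20 min
3. the amount of monomer in chains, in percent of the free monomer charged of the flask you put last, at 20 min

Amber shows the loss: it reads 79.7% at 3.00 min but 65.2% at 10.0 min. A loading in mol% hides what the flask holds, so I reckon with c(initiator), loading times c(free monomer). Amber reads short of the full scale by 34.8% on 0.00648 M, and if I assume that this whole shortfall is loss, the ratio, 53.7 /M, is my loss yardstick, the fraction of the charge lost from the chains per mole per litre of initiator charged; I carry it unchanged from −14 °C, which is a guess.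

Turn the loading first. By hand, gamma's 0.00480 M against theta's 0.00160 M raises the loss, from 8.59% to 25.8%.

Turn c(free monomer) next. Lowering it at a fixed loading lowers c(initiator), and with it my reckoned loss, but also the pseudo-first-order rate constant of monomer use, k times c(initiator). Blue's late slope at −25 °C gives k of 119 /M/min, amber's first reading at −14 °C gives 289 /M/min, and for −20 °C, which lies between those temperatures, I take their geometric mean, 185 /M/min. The portions are in on average for 18.0 min, so I reckon that epsilon keeps 18.9% free.

My reckoning gives zeta 91.3%, theta 90.9%, epsilon 78.5% and gamma 74.2%, with the top pair too close to separate.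

The forecast differs: theta > gamma > zeta > epsilon, with 85% for theta and 40% for epsilon, reading amber as “a true free-monomer floor near 0.28 M at −14 °C”.

The flasks give theta > zeta > gamma > epsilon, from 97.7% in theta to 75.7% in epsilon.

    2 initiator → spent initiator B (k = 4.40 /M/s, Ea = 44.0 kJ/mol)
    free monomer + initiator → living end + monomer in chains (k = 0.190 /M/s, Ea = 47.0 kJ/mol)
    initiator + monomer in chains → initiator + over-reaction product (k = 5.90 /M/s, Ea = 39.0 kJ/mol)
    free monomer + living end → monomer in chains + living end, rate k4*[living end]*[free monomer] (k = 4.00 /M/s, Ea = 42.0 kJ/mol)
    initiator → spent initiator A (k = 0.0210 /s, Ea = 66.0 kJ/mol)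
    (constants at −20 °C)

In theta at 4.21 min, initiator has a half-life of 0.15 min by its step with free monomer, far shorter than the 13 min of monomer in chains by over-reaction, and theta ends with 1.98% over-reaction product. Gamma ends with 19.6% over-reaction product, where the yardstick gave a loss of 25.8%. For theta's neighbour at 0.8 mol%, the yardstick gives 65.6%, and that flask holds 68.8% in chains.

Readings and results come from a simulation for an exercise; noise was put on by code.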